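The earlier runs and the new flask come from a simulation with made-up constants, noise included.

5 questions stood on the board for the 0.035 M flask at 10 h, and Sunday's run had read G and Z but neither X nor D.

| flask | G | remark | time |
|---|---|---|---|
| Sunday's | 0.070 M | run made earlier |  |
| flask | 0.035 M |  | 10 h |

Sunday's run (percent of the G charged)

| time / min | G / % | Z / % |
|---|---|---|
| 5.00 | 39.8 | 19.5 |
| 15.0 | 20.7 | 15.6 |
| 30.0 | 18.9 | 15.7 |
| 40.0 | 19.7 | 14.8 |
| 60.0 | 18.4 | 15.3 |

(each reading ± 0.5 percentage points)

- why nothing more happens at 10 h, or that something still does (it is still moving / forward and back rates have come level / all of G has reacted)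
- part of the G gone at 10 h
- the Z standing at 10 h, as a percentage of the G charged
- the X standing at 10 h, as a percentage of the G charged
- the D standing at 10 h, as a percentage of the G charged

- the reaction counts as stopped when no species that holds the G changes by six tenths of a point or more over the second half of the time

I took Sunday's run in slow motion through its remainder: what was charged, minus [G], minus [Z]. This is the closure of the mass balance, if each G becomes one of something.

In the first instants, up to 5.00 min, [G] fell to 39.8%. [Z] stood at 19.5%, above its later 15.3%, so I read Z as made first and then passed on. The remainder was 40.7%. In the middle, at 15.0 min, it was 63.7%. From 30.0 min on, the readings lay flat within their scatter, and their means gave 65.7%. I called this W, the plateau remainder, the share of the charge standing neither as G nor as Z.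

I took the gap below W as closing in first-order fashion, halving every τ, and got a rough τ from one reading of Sunday's run:

gap at 5.00 min = 65.7% − 40.7% = 25.0%

τ = 5.00 min · ln 2 / ln(W / gap) = 3.59 min

10 h / τ = 167

Sunday's [G] stayed flat near 18.4%, and 10 h is far longer than τ, so I expected forward and back rates to stand level in the 0.035 M flask at 10 h. Sunday's run had a single charge, so its readings showed nothing of what the charge does. I assumed one-to-one steps, which carry the percentages from 0.070 M to 0.035 M. X and D together should then equal W, and the readings did not give their split.

The forecast said forward and back rates have come level, with 85% of G gone, Z 16%, X 85% and D 69%, adding that “The X and D values are weakly determined”. Its X and D add to 154%, more than my W.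

    G ⇌ Z (K = 0.820, k = 0.00305 /s)
    G ⇌ X (K = 2.80, k = 0.00135 /s)
    Z ⇌ X (k = 0.00315 /s)
    Z ⇌ D (K = 0.760, k = 0.00243 /s)

The flask's answer on the end was: forward and back rates have come level. It had 80.9% of G gone, Z 15.6%, X 53.4% and D 11.9%. In this flask X and D add to 65.3%, close to W, and there the forecast and the flask part. I applied the same reckoning to the neighbouring flask, charged with 0.0088 M of G and read at 10.0 h. It held G 19% and Z 15.6%, so W should again stand for X and D together. That flask held X 53.4% and D 11.9%, together 65.3%, against a W of 65.7%.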